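**Plan**

- Retrosynthesis first re-methylates the 5-OH, then opens ring C at three bonds: C4a–C4, C4–C3 and O1–C2.
- Enabling feature: in ring C the C4 carbonyl sits between ring A carbon C4a and the C3=C2 unit; C2 carries ring B and is tied to ring A carbon C8a through O1. This array maps onto an ortho-iodophenol (I at C4a, OH at C8a), one CO (C4) and a terminal arylacetylene (C3, C2, ring B).
- Forward, ring A is made as 6-iodo-2,3,5-trimethoxyphenol from 2-hydroxy-4,6-dimethoxybenzaldehyde (MOM ether, Baeyer–Villiger oxidation, methylation, MOM-directed lithiation/iodination, deprotection).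
- Ring B comes as 2-ethynyl-1,4-dimethoxybenzene from 2,5-dimethoxybenzaldehyde; a palladium-catalysed carbonylative annulation then joins both arenes and CO and closes ring C in one operation.
- Chelation-controlled BCl3 cleavage of the 5-methyl ether ends the route; the target has no stereogenic element, so no stereochemistry has to be set.

Key step: step 7

Remark on the chemistry: enaminone 14 is written as the E isomer expected from addition of a secondary amine to an ynone; its push-pull double bond rotates easily and either geometry should close to the same flavone.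

**Route**

Step 1
Reactants: 1 2-hydroxy-4,6-dimethoxybenzaldehyde
Product: 2 2,4-dimethoxy-6-(methoxymethoxy)benzaldehyde
Conditions: NaH, DMF, 0 °C; MOMCl, 0 °C → rt
Reagents that add atoms: chloromethyl methyl ether (MOMCl), COCCl
Why: Deprotonation of the chelated phenol and O-alkylation by the reactive α-chloro ether (Williamson-type acetal formation) should give the MOM ether, which later serves as the ortho-directing group, while the non-enolisable aldehyde is untouched.

Step 2
Reactants: 2 2,4-dimethoxy-6-(methoxymethoxy)benzaldehyde
Product: 4 2,4-dimethoxy-6-(methoxymethoxy)phenol, via aryl formate 3 (not isolated)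
Conditions: mCPBA, CH2Cl2, 0 °C → rt; aq. NaHCO3 wash; then K2CO3 (cat.), MeOH, rt, under N2
Reagents that add atoms: 3-chloroperoxybenzoic acid (mCPBA), O=C(OO)c1cccc(Cl)c1
Why: In this Baeyer–Villiger (Dakin-type) oxidation the electron-rich trialkoxyaryl group should migrate in preference to hydrogen, and the resulting formate is cleaved by base-catalysed transesterification that leaves the MOM acetal and the methyl ethers intact.

Step 3
Reactants: 4 2,4-dimethoxy-6-(methoxymethoxy)phenol
Product: 5 1,2,5-trimethoxy-3-(methoxymethoxy)benzene
Conditions: MeI, K2CO3, acetone, reflux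
Reagents that add atoms: iodomethane, CI
Why: Williamson methylation of the phenoxide should proceed cleanly because the MOM acetal is stable to base and no other nucleophilic site is present.

Step 4
Reactants: 5 1,2,5-trimethoxy-3-(methoxymethoxy)benzene
Product: 7 2-iodo-1,4,5-trimethoxy-3-(methoxymethoxy)benzene, via aryllithium 6 (not isolated)
Conditions: n-BuLi, THF, −20 → 0 °C; then I2, THF, −78 °C → rt
Reagents that add atoms: iodine, II
Why: In this directed ortho-metalation the bidentate MOM acetal and the neighbouring methoxy group should together deliver lithium to the only free carbon ortho to the acetal, a stronger director than the two methoxy groups flanking the other free position, and iodine traps the aryllithium.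

Step 5
Reactants: 7 2-iodo-1,4,5-trimethoxy-3-(methoxymethoxy)benzene
Product: 8 6-iodo-2,3,5-trimethoxyphenol
Conditions: HCl (0.5 M in MeOH), rt
Reagents that add atoms: none
Why: Acid-catalysed acetal exchange with methanol should free the phenol under conditions dilute and cool enough to spare the methyl ethers and to avoid protodeiodination of the electron-rich ring.

Step 6
Reactants: 9 2,5-dimethoxybenzaldehyde
Product: 11 2-ethynyl-1,4-dimethoxybenzene, via diazoalkene 10 (not isolated)
Conditions: dimethyl (1-diazo-2-oxopropyl)phosphonate, K2CO3, MeOH, rt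
Reagents that add atoms: dimethyl (1-diazo-2-oxopropyl)phosphonate (Ohira–Bestmann reagent), COP(=O)(OC)C(=[N+]=[N-])C(C)=O
Why: In the Ohira–Bestmann variant of the Seyferth–Gilbert homologation, methanolysis of the reagent gives the diazomethylphosphonate anion, Horner–Wadsworth–Emmons-type olefination of the aldehyde gives the diazoalkene, and loss of N2 with 1,2-hydrogen shift should give the terminal alkyne.

Step 7
Reactants: 8 6-iodo-2,3,5-trimethoxyphenol; 11 2-ethynyl-1,4-dimethoxybenzene; 12 carbon monoxide
Product: 15 2-(2,5-dimethoxyphenyl)-5,7,8-trimethoxy-4H-chromen-4-one, via hydroxyaryl ynone 13 (not isolated), via enaminone 14 (not isolated)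
Conditions: PdCl2(PPh3)2 (5 mol %), CO (20 atm), Et2NH, 120 °C, autoclave
Reagents that add atoms: none
Why: Zerovalent palladium formed in situ from PdCl2(PPh3)2 inserts into the C–I bond of 8, CO insertion gives an aroylpalladium iodide, and amine-assisted coupling with the terminal C–H of 11 (a carbonylative Sonogashira-type step) releases ynone 13, creating C4a–C4 and C4–C3. Et2NH then adds to the ynone to give the vinylogous amide 14, whose phenolic oxygen attacks the amine-bearing carbon and expels Et2NH, forming O1–C2. The closest known reaction type is the palladium-catalysed carbonylative annulation of ortho-iodophenols with terminal arylacetylenes under CO pressure in a secondary amine, which delivers flavones. Ring C closes in the 6-endo mode by addition–elimination at C2, and no stereocenter is formed. The step needs acylation before alkyne coupling (otherwise a 2-arylbenzofuran results) and 6-endo over 5-exo closure (otherwise an aurone): CO pressure together with fast CO insertion into the electron-rich arylpalladium should secure the first, and the amine adduct, which makes C2 the electrophilic carbon, should secure the second. The iodine sits between the hydroxyl-bearing carbon and the carbon carrying the future C5 methoxy group, which fixes C4a as the acylated atom and so the orientation of ring A.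

Step 8
Reactants: 15 2-(2,5-dimethoxyphenyl)-5,7,8-trimethoxy-4H-chromen-4-one
Product: 17 5-hydroxy-7,8,2',5'-tetramethoxyflavone, via aryl dichloroborinate 16 (not isolated)
Conditions: BCl3 (1.2 equiv), CH2Cl2, −78 → 0 °C; then H2O
Reagents that add atoms: none
Why: In this chelation-controlled Lewis-acid ether cleavage, BCl3 should bind between the C4 carbonyl oxygen and the peri 5-methoxy oxygen so that chloride removes only that methyl group, the other four methoxy groups lack such a neighbouring carbonyl, and water hydrolyses the boron aryloxide to the free 5-OH.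

**Compound list**

1 | 2-hydroxy-4,6-dimethoxybenzaldehyde | COc1cc(O)c(C=O)c(OC)c1 | starting material
2 | 2,4-dimethoxy-6-(methoxymethoxy)benzaldehyde | COCOc1cc(OC)cc(OC)c1C=O | intermediate
3 | 2,4-dimethoxy-6-(methoxymethoxy)phenyl formate | COCOc1cc(OC)cc(OC)c1OC=O | intermediate
4 | 2,4-dimethoxy-6-(methoxymethoxy)phenol | COCOc1cc(OC)cc(OC)c1O | intermediate
5 | 1,2,5-trimethoxy-3-(methoxymethoxy)benzene | COCOc1cc(OC)cc(OC)c1OC | intermediate
6 | [3,4,6-trimethoxy-2-(methoxymethoxy)phenyl]lithium | [Li]c1c(OCOC)c(OC)c(OC)cc1OC | intermediate
7 | 2-iodo-1,4,5-trimethoxy-3-(methoxymethoxy)benzene | COCOc1c(I)c(OC)cc(OC)c1OC | intermediate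
8 | 6-iodo-2,3,5-trimethoxyphenol | COc1cc(OC)c(I)c(O)c1OC | intermediate
9 | 2,5-dimethoxybenzaldehyde | COc1ccc(OC)c(C=O)c1 | starting material
10 | 2-(2-diazoethenyl)-1,4-dimethoxybenzene | COc1ccc(OC)c(C=C=[N+]=[N-])c1 | intermediate
11 | 2-ethynyl-1,4-dimethoxybenzene | COc1ccc(OC)c(C#C)c1 | intermediate
12 | carbon monoxide | [C-]#[O+] | starting material
13 | 3-(2,5-dimethoxyphenyl)-1-(2-hydroxy-3,4,6-trimethoxyphenyl)prop-2-yn-1-one | COc1ccc(OC)c(C#CC(=O)c2c(O)c(OC)c(OC)cc2OC)c1 | intermediate
14 | (E)-3-(diethylamino)-3-(2,5-dimethoxyphenyl)-1-(2-hydroxy-3,4,6-trimethoxyphenyl)prop-2-en-1-one | CCN(CC)/C(=C/C(=O)c1c(O)c(OC)c(OC)cc1OC)c1cc(OC)ccc1OC | intermediate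
15 | 2-(2,5-dimethoxyphenyl)-5,7,8-trimethoxy-4H-chromen-4-one | COc1ccc(OC)c(-c2cc(=O)c3c(OC)cc(OC)c(OC)c3o2)c1 | intermediate
16 | 2-(2,5-dimethoxyphenyl)-7,8-dimethoxy-4-oxo-4H-chromen-5-yl dichloroborinate | COc1ccc(OC)c(-c2cc(=O)c3c(OB(Cl)Cl)cc(OC)c(OC)c3o2)c1 | intermediate
17 | 5-hydroxy-7,8,2',5'-tetramethoxyflavone, i.e. 2-(2,5-dimethoxyphenyl)-5-hydroxy-7,8-dimethoxy-4H-chromen-4-one | COc1ccc(OC)c(-c2cc(=O)c3c(O)cc(OC)c(OC)c3o2)c1 | target

**Count and risks**

Total step count: 8. Longest linear sequence: 7 steps (steps 1, 2, 3, 4, 5, 7, 8).

Steps most likely to fail: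

Step 7. Several processes could divert the annulation:
- oxidative addition into the C–I bond, which is flanked by two oxygen substituents on an electron-rich ring, may be slow;
- alkyne coupling may run ahead of CO insertion and end in a benzofuran;
- diethylamine may intercept the aroylpalladium as an amide;
- the ring may close in the 5-exo sense.

The fallback is a palladium-free, stepwise construction of the same three bonds that sets out from 7 and 11. Alkyne 11 would be deprotonated (n-BuLi, THF, −78 °C) and acylated with N-methoxy-N-methylcarbamoyl chloride to give N-methoxy-N-methyl-3-(2,5-dimethoxyphenyl)prop-2-ynamide F1. Iodine–lithium exchange on 7 (n-BuLi, THF, −78 °C) would regenerate aryllithium 6 with defined regiochemistry, and its addition to F1 should give 3-(2,5-dimethoxyphenyl)-1-[3,4,6-trimethoxy-2-(methoxymethoxy)phenyl]prop-2-yn-1-one F2. HCl in MeOH would remove the MOM group to give 13, and warming with Et2NH in EtOH should close ring C through 14, returning to the route at 15.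

Step 4. Deprotonation may compete at the ring position between the two methoxy groups, which would place iodine para to the masked phenol and give an iodide that cannot annulate. The fallback changes the directing group to the stronger O-carbamate and sets out from 5. HCl in MeOH would give 2,3,5-trimethoxyphenol F3, and NaH with ClCONEt2 in THF would give 2,3,5-trimethoxyphenyl N,N-diethylcarbamate F4. Lithiation with s-BuLi and TMEDA in THF at −78 °C, with I2 added at that temperature to forestall the anionic ortho-Fries shift, should give 2-iodo-3,5,6-trimethoxyphenyl N,N-diethylcarbamate F5, since the only free position ortho to the carbamate is the desired one. NaOH in EtOH at reflux would cleave the carbamate and return to the route at 8.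

Step 8. The Lewis acid may go on to cleave further ethers, most likely within the vicinal 7,8-dimethoxy pair or at the 2'-methoxy group, giving a mixture of partly demethylated flavones. The fallback replaces selective cleavage by exhaustive cleavage and selective re-methylation and sets out from 15. Excess BBr3 (CH2Cl2, −78 °C → rt) would give 2-(2,5-dihydroxyphenyl)-5,7,8-trihydroxy-4H-chromen-4-one F6. MeI (4 equiv) with K2CO3 in acetone under argon should then methylate the four free hydroxyls and leave the 5-OH, which is hydrogen-bonded to the C4 carbonyl and the least nucleophilic, arriving at 17.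

**Further compounds**

F1 | step 7 | N-methoxy-N-methyl-3-(2,5-dimethoxyphenyl)prop-2-ynamide | COc1ccc(OC)c(C#CC(=O)N(C)OC)c1
F2 | step 7 | 3-(2,5-dimethoxyphenyl)-1-[3,4,6-trimethoxy-2-(methoxymethoxy)phenyl]prop-2-yn-1-one | COCOc1c(C(=O)C#Cc2cc(OC)ccc2OC)c(OC)cc(OC)c1OC
F3 | step 4 | 2,3,5-trimethoxyphenol | COc1cc(O)c(OC)c(OC)c1
F4 | step 4 | 2,3,5-trimethoxyphenyl N,N-diethylcarbamate | CCN(CC)C(=O)Oc1cc(OC)cc(OC)c1OC
F5 | step 4 | 2-iodo-3,5,6-trimethoxyphenyl N,N-diethylcarbamate | CCN(CC)C(=O)Oc1c(I)c(OC)cc(OC)c1OC
F6 | step 8 | 2-(2,5-dihydroxyphenyl)-5,7,8-trihydroxy-4H-chromen-4-one | O=c1cc(-c2cc(O)ccc2O)oc2c(O)c(O)cc(O)c12
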